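**Remark on the chemistry (assumptions):** target 16 is achiral; the bicyclic intermediate 15 is formed as a racemate and its stereocentres disappear on aromatisation. Compounds 1, 3 and 10 and the reagents named in the steps are taken as purchasable.

## Analysis of the target

Compound 16 is a flavone: a 4H-chromen-4-one (rings A and C) with a benzene ring B on C2. Ring A carries a hydroxyl on C5 and methoxy groups on C6 and C7; ring B carries methoxy groups on C2' and C3' and a hydroxyl on C5'. There is no stereocentre, so the problem is one of connectivity and of telling six oxygen substituents apart. The C5 hydroxyl is hydrogen-bonded to the C4 carbonyl and is unreactive. The C5' hydroxyl is a free phenol para to a methoxy group (a hydroquinone monoether) and is easily oxidised, and the pyranone can be opened by hard nucleophiles at C2. The main difficulty is ring B: in its 1,2,3,5 pattern C1' is ortho to one methoxy group and meta to the hydroxyl, so no oxygen substituent directs an electrophile or a metalation to C1', and the lone hydroxyl must be distinguished from two methoxy groups. The strategy rests on the fact that the C5' hydroxyl is para to the C2' methoxy group with the C3' methoxy group alongside, while C1' and C6' carry no oxygen. This is the pattern left when 2,3-dimethoxyfuran adds across an alkyne and the oxygen bridge opens: the furan oxygen becomes the C5' hydroxyl, furan C2 and C3 become C2' and C3', and the alkyne carbons become C1' and C6'. Ring B can therefore be built last on a chromone that carries an ethynyl group on C2.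

## Retrosynthetic reasoning

**Ring B (16 to 9 and 14).** The bonds C1'–C2' and C5'–C6' are cut, which removes ring B and leaves alkyne 9 and furan 14. Cutting here, and not at the C2–C1' biaryl-type bond or inside ring C, means that no benzene building block with the 1,2,3,5 oxygen pattern has to be made. The forward reaction is a [4+2] cycloaddition to the oxanorbornadiene 15, followed by opening of the oxygen bridge. It has to join the unsubstituted furan C5 to the terminal alkyne carbon, and the bridge has to open at the methoxy-bearing bridgehead. The C5 hydroxyl is left free in 9 because it is chelated, and its hydrogen bond to the C4 carbonyl increases the pull of the pyranone on the alkyne.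

**Furan 14 back to 10.** Furan 14 is a ketene acetal and cannot be stored, so it is released last by decarboxylation of acid 13, which comes from ester 12. The two methoxy C–O bonds of 12 are traced to dibromide 10 through 11. The bromine on C5 is activated for addition–elimination by the ester; the bromine on C4 needs copper catalysis. Making 14 by O-alkylation of a butenolide enolate was considered and set aside, because such enolates alkylate on carbon as readily as on oxygen.

**Alkyne 9 back to aldehyde 8.** The terminal alkyne carbon is removed, giving aldehyde 8. A one-carbon homologation of a non-enolisable aldehyde is the shortest way to a terminal alkyne on C2, and it avoids organometallic reagents that would attack the pyranone.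

**Aldehyde 8 back to ester 6.** Aldehyde 8 is taken back through alcohol 7 to ester 6. Two oxidation-level steps are used because each is selective on a chromone, whereas a direct partial reduction of the ester would not be.

**Ester 6 back to 5.** The C5 hydroxyl of 6 comes from the C5 methoxy group of 5 by chelation-controlled cleavage. The cleavage is placed here, before the alkyne exists, so that the Lewis acid and the halide never meet the activated triple bond.

**Ring C (5 back to 2 and 3).** Cutting C2–C3 and O1–C2 of the pyranone gives acetophenone 2 and diethyl oxalate 3. The forward reaction is a Claisen condensation to diketo ester 4 and acid cyclodehydration.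

**Acetophenone 2 back to 1.** Removing the acetyl group from 2 gives phenol 1, whose two positions ortho to the hydroxyl are equivalent, so the acylation has only one outcome.

## Alternatives that were turned down

**Alternative 1:** Ring C is disconnected at O1–C8a. Forward, the diaryl 1,3-diketone A2 (3-[3-oxo-3-(2,3,4-trimethoxyphenyl)propanoyl]-4,5-dimethoxyphenyl methanesulfonate) is oxidised at a carbon anode in a fluorinated alcohol; the enol oxygen attacks the one free ortho C–H of the trimethoxyphenyl ring, giving the flavone mesylate A1.
- For: ring A needs no phenol or halogen, and the oxidant is electric current.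
- Against: the anodic C–O closure is itself without close precedent on a tetra-oxygenated substrate. Both arenes and the product A1 are oxidisable. Attack at the methoxy-bearing ortho carbon with loss of methanol would give the wrong ring A pattern.
- Step economy: A2 requires a ring B acid that already has the 1,2,3,5 pattern, and A1 is still two steps (mesylate removal, C5 demethylation) from 16.
- Comparison: this alternative is no more certain than the chosen key step and does not solve ring B. The chosen strategy builds ring B and ends at 16 directly.

**Alternative 2:** Ring A is disconnected at C7–C8 and C5–C6. Forward, the methyl group of pyranone ester A4 (methyl 6-[5-(benzyloxy)-2,3-dimethoxyphenyl]-2-methyl-4-oxo-4H-pyran-3-carboxylate) is deprotonated with excess lithium amide base and acylated by methyl methoxyacetate A5; the new ketone enolate closes onto the ester to give A3.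
- For: the ring A oxygens arrive already differentiated (C5 and C7 hydroxyl, C6 methoxy), so no Lewis-acid demethylation is needed. On this point it is stronger than the chosen route; the later selective methylation of the C7 hydroxyl beside the chelated C5 hydroxyl is dependable.
- Against: A4 is a multistep compound that again needs the pre-formed ring B. The double condensation uses an enolisable ester that can self-condense, and a pyranone that can be attacked at its ring carbons. Methylation and debenzylation follow.
- Comparison: the chosen strategy gives up the built-in ring A differentiation for one chelation-controlled demethylation on a robust ester, and in return needs no ring B building block.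

**Alternative 3:** Ring C is disconnected at C4a–C4, C4–C3 and O1–C2. Forward, iodophenol A7 (2-iodo-3,4,5-trimethoxyphenol), carbon monoxide A9 and arylacetylene A8 (5-(benzyloxy)-1-ethynyl-2,3-dimethoxybenzene) are combined under a palladium–phosphine catalyst in a secondary amine, giving flavone A6.
- For: three bonds form in one step from two fragments, and the carbonylative coupling–cyclisation is an established way to flavones. In precedent and convergence this alternative is stronger than the chosen key step.
- Against: the iodine of A7 is flanked by hydroxyl and methoxy on a very electron-rich ring, so oxidative addition and CO insertion are slow. Direct coupling without CO (leading to a benzofuran) and five-membered closure (aurone) compete.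
- Step economy: A8 has to be made by several steps of arene chemistry to install the 1,2,3,5 pattern, and A6 still needs debenzylation and C5 demethylation.
- Comparison: the chosen strategy accepts a less certain key step; in exchange ring B comes from a three-step furan and no protecting group has to be removed at the end.

Key step: step 10

## Route

Step 1
Reactants: 1 3,4,5-trimethoxyphenol
Product: 2 1-(6-hydroxy-2,3,4-trimethoxyphenyl)ethan-1-one
Conditions: BF3·OEt2, AcOH, 90 °C; then aq NaOAc
Reagents that add atoms: acetic acid, CC(=O)O
Why: Friedel–Crafts C-acylation of an electron-rich phenol (Nencki/Fries manifold); the two positions ortho to the hydroxyl are equivalent, and the product is held as a BF2 chelate that prevents a second acylation.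

Step 2
Reactants: 2 1-(6-hydroxy-2,3,4-trimethoxyphenyl)ethan-1-one; 3 diethyl oxalate
Product: 5 ethyl 5,6,7-trimethoxy-4-oxo-4H-chromene-2-carboxylate, via diketo ester 4 (not isolated)
Conditions: NaOEt, EtOH, reflux; then conc. HCl, EtOH, reflux
Reagents that add atoms: none
Why: Crossed Claisen condensation of the methyl ketone enolate with the non-enolisable oxalate gives 4; acid then promotes addition of the phenol to the 2-keto group and dehydration, the standard chromone-2-carboxylate synthesis.

Step 3
Reactants: 5 ethyl 5,6,7-trimethoxy-4-oxo-4H-chromene-2-carboxylate
Product: 6 ethyl 5-hydroxy-6,7-dimethoxy-4-oxo-4H-chromene-2-carboxylate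
Conditions: BCl3, CH2Cl2, −78 → 0 °C; then aq NaHCO3
Reagents that add atoms: none
Why: Chelation-controlled aryl methyl ether cleavage: BCl3 bridges the C4 carbonyl and the peri C5 methoxy oxygen, so chloride removes only that methyl group, while the ester and the other methoxy groups should survive at low temperature.

Step 4
Reactants: 6 ethyl 5-hydroxy-6,7-dimethoxy-4-oxo-4H-chromene-2-carboxylate
Product: 7 5-hydroxy-2-(hydroxymethyl)-6,7-dimethoxy-4H-chromen-4-one
Conditions: NaBH4, MeOH–THF, 0 °C; then aq NH4Cl
Reagents that add atoms: none
Why: Chemoselective borohydride reduction of the activated ester on the electron-poor C2 of a chromone; the pyranone carbonyl is a chelated vinylogous ester (a phenoxide under these conditions) and should not be attacked at 0 °C.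

Step 5
Reactants: 7 5-hydroxy-2-(hydroxymethyl)-6,7-dimethoxy-4H-chromen-4-one
Product: 8 5-hydroxy-6,7-dimethoxy-4-oxo-4H-chromene-2-carbaldehyde
Conditions: activated MnO2, CH2Cl2, rt
Reagents that add atoms: none
Why: MnO2 oxidation of an allylic-type primary alcohol (the carbinol is on the C2=C3 double bond) stops at the aldehyde, and the hydrogen-bonded C5 phenol should not be oxidised.

Step 6
Reactants: 8 5-hydroxy-6,7-dimethoxy-4-oxo-4H-chromene-2-carbaldehyde
Product: 9 2-ethynyl-5-hydroxy-6,7-dimethoxy-4H-chromen-4-one
Conditions: dimethyl (1-diazo-2-oxopropyl)phosphonate, K2CO3, MeOH, 0 °C → rt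
Reagents that add atoms: dimethyl (1-diazo-2-oxopropyl)phosphonate, CC(=O)C(=[N+]=[N-])P(=O)(OC)OC
Why: Ohira–Bestmann (Seyferth–Gilbert) homologation: methanolysis of the reagent gives the diazomethylphosphonate anion, which adds to the non-enolisable aldehyde; phosphate elimination, loss of N2 and a 1,2-hydrogen shift give the terminal alkyne. The C5 hydroxyl is present as its phenoxide, which lowers the electrophilicity of the pyranone toward methoxide.

Step 7
Reactants: 10 methyl 4,5-dibromofuran-2-carboxylate
Product: 12 methyl 4,5-dimethoxyfuran-2-carboxylate, via bromo methoxy furoate 11 (not isolated)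
Conditions: NaOMe, MeOH, reflux; then CuBr (cat.), DMF, 100 °C
Reagents that add atoms: sodium methoxide, [Na+].[O-]C
Why: Addition–elimination at C5, which is activated by the C2 ester, gives 11; an Ullmann-type methoxylation catalysed by CuBr then replaces the unactivated C4 bromine, as in the preparation of methoxythiophenes from bromothiophenes.

Step 8
Reactants: 12 methyl 4,5-dimethoxyfuran-2-carboxylate
Product: 13 4,5-dimethoxyfuran-2-carboxylic acid
Conditions: NaOH, MeOH–H2O, rt; then cold dilute HCl to pH 3
Reagents that add atoms: sodium hydroxide, [Na+].[OH-]
Why: Ester saponification; the carboxyl group makes this furan far less acid-labile than 14, so brief cold acidification should release the acid intact.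

Step 9
Reactants: 13 4,5-dimethoxyfuran-2-carboxylic acid
Product: 14 2,3-dimethoxyfuran
Conditions: Cu powder, quinoline, 180–200 °C, product distilled out under argon into a base-washed receiver
Reagents that add atoms: none
Why: Copper–quinoline protodecarboxylation of an electron-rich 2-furoic acid, the reaction type that gives 2-alkoxyfurans from 5-alkoxy-2-furoic acids; the volatile product leaves the hot basic medium as it forms.

Step 10
Reactants: 9 2-ethynyl-5-hydroxy-6,7-dimethoxy-4H-chromen-4-one; 14 2,3-dimethoxyfuran
Product: 16 5-hydroxy-2-(5-hydroxy-2,3-dimethoxyphenyl)-6,7-dimethoxy-4H-chromen-4-one, via oxanorbornadiene 15 (not isolated)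
Conditions: 14 (3 equiv), toluene, 80 °C, sealed tube, argon; then CF3CO2H (5 mol %), 0 °C → rt
Reagents that add atoms: none
Why: Proposed new method: a [4+2] cycloaddition of a furan bearing methoxy groups on C2 and C3 with a terminal alkyne activated only through a conjugated pyranone (a vinylogous ynone) has not been shown; the closest known reaction type is the Diels–Alder benzannulation of 2-alkoxyfurans with propiolates, ynones and acetylenedicarboxylates to 4-alkoxyphenols. The electron-rich diene 14 should add across the alkyne of 9 in an asynchronous, normal-electron-demand sense, the furan C5–H terminus bonding first to the terminal alkyne carbon (C5'–C6') and the methoxy-bearing C2 closing on the internal carbon (C1'–C2'); ring B is thus closed as a six-membered ring by intermolecular [4+2] cycloaddition. In 15 the bridging C–O bond at the ketal bridgehead ionises to a methoxy-stabilised oxocarbenium ion, and loss of the proton from the other bridgehead aromatises the ring, so the furan oxygen ends as the C5' hydroxyl. The two bridgehead stereocentres of 15 form as a racemate and are destroyed on aromatisation, so nothing has to be controlled. Regioselectivity is needed, and should come from pairing the most nucleophilic free α-position of the furan (C5, conjugated with the 2-methoxy group) with the electrophilic alkyne terminus, helped by the hindrance at the fully substituted C2; the 3-methoxy group works against this bias, so it is weaker than in a plain 2-alkoxyfuran. Chemoselectivity for the alkyne over the C2–C3 bond of the pyranone follows from that bond being a trisubstituted, oxygen-substituted vinylogous ester alkene. The acid is added only after the cycloaddition, because 14 is a ketene acetal and would be destroyed by it.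

## Compound list

1 | 3,4,5-trimethoxyphenol | COc1cc(O)cc(OC)c1OC | starting material
2 | 1-(6-hydroxy-2,3,4-trimethoxyphenyl)ethan-1-one | CC(=O)c1c(O)cc(OC)c(OC)c1OC | intermediate
3 | diethyl oxalate | CCOC(=O)C(=O)OCC | starting material
4 | ethyl 4-(6-hydroxy-2,3,4-trimethoxyphenyl)-2,4-dioxobutanoate | CCOC(=O)C(=O)CC(=O)c1c(O)cc(OC)c(OC)c1OC | intermediate
5 | ethyl 5,6,7-trimethoxy-4-oxo-4H-chromene-2-carboxylate | CCOC(=O)c1cc(=O)c2c(OC)c(OC)c(OC)cc2o1 | intermediate
6 | ethyl 5-hydroxy-6,7-dimethoxy-4-oxo-4H-chromene-2-carboxylate | CCOC(=O)c1cc(=O)c2c(O)c(OC)c(OC)cc2o1 | intermediate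
7 | 5-hydroxy-2-(hydroxymethyl)-6,7-dimethoxy-4H-chromen-4-one | OCc1cc(=O)c2c(O)c(OC)c(OC)cc2o1 | intermediate
8 | 5-hydroxy-6,7-dimethoxy-4-oxo-4H-chromene-2-carbaldehyde | O=Cc1cc(=O)c2c(O)c(OC)c(OC)cc2o1 | intermediate
9 | 2-ethynyl-5-hydroxy-6,7-dimethoxy-4H-chromen-4-one | C#Cc1cc(=O)c2c(O)c(OC)c(OC)cc2o1 | intermediate
10 | methyl 4,5-dibromofuran-2-carboxylate | COC(=O)c1cc(Br)c(Br)o1 | starting material
11 | methyl 4-bromo-5-methoxyfuran-2-carboxylate | COC(=O)c1cc(Br)c(OC)o1 | intermediate
12 | methyl 4,5-dimethoxyfuran-2-carboxylate | COC(=O)c1cc(OC)c(OC)o1 | intermediate
13 | 4,5-dimethoxyfuran-2-carboxylic acid | OC(=O)c1cc(OC)c(OC)o1 | intermediate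
14 | 2,3-dimethoxyfuran | COc1ccoc1OC | intermediate
15 | 2-(1,6-dimethoxy-7-oxabicyclo[2.2.1]hepta-2,5-dien-2-yl)-5-hydroxy-6,7-dimethoxy-4H-chromen-4-one (racemic; the two bridgehead centres are tied to each other by the bicycle) | COC1=CC2OC1(OC)C(c1cc(=O)c3c(O)c(OC)c(OC)cc3o1)=C2 | intermediate
16 | 5-hydroxy-2-(5-hydroxy-2,3-dimethoxyphenyl)-6,7-dimethoxy-4H-chromen-4-one | COc1cc(O)cc(-c2cc(=O)c3c(O)c(OC)c(OC)cc3o2)c1OC | target

## Step count and risks

Total step count: 10 (steps 1–6 to alkyne 9, steps 7–9 to furan 14, step 10 joins them).
Longest linear sequence: 7 steps (1 → 2 → 5 → 6 → 7 → 8 → 9 → 16).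

**Step 10 (key step, proposed new method).** The most likely failure is that the cycloaddition is too slow at temperatures the furan tolerates, so that thermal or trace-acid decomposition of 14 outruns addition to an alkyne with only vinylogous activation. Two further failures are possible: the first C–C bond forms but the dipolar intermediate collapses by proton transfer to an alkenylated furan instead of closing, or the furan attacks through its methoxy-bearing C2 and gives the regioisomeric ring B. The fallback uses known flavone chemistry and sets out from 2. Claisen–Schmidt condensation of 2 with purchased 5-bromo-2,3-dimethoxybenzaldehyde (KOH, EtOH, rt) should give (E)-3-(5-bromo-2,3-dimethoxyphenyl)-1-(6-hydroxy-2,3,4-trimethoxyphenyl)prop-2-en-1-one F1. Oxidative cyclisation (I2 cat., DMSO, 120 °C) should give 2-(5-bromo-2,3-dimethoxyphenyl)-5,6,7-trimethoxy-4H-chromen-4-one F2. Miyaura borylation (bis(pinacolato)diboron, PdCl2(dppf), KOAc, dioxane, 90 °C) should give the pinacol boronate 2-[2,3-dimethoxy-5-(4,4,5,5-tetramethyl-1,3,2-dioxaborolan-2-yl)phenyl]-5,6,7-trimethoxy-4H-chromen-4-one F3. Oxidation (NaBO3·4H2O, THF–H2O, rt) should give 2-(5-hydroxy-2,3-dimethoxyphenyl)-5,6,7-trimethoxy-4H-chromen-4-one F4. Chelation-controlled C5 demethylation (BCl3, CH2Cl2, −78 → 0 °C) then returns to the route at 16.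

**Step 6.** The activation that the key step relies on also makes 9 a conjugate acceptor, so methoxide may add to the terminal alkyne carbon, or to C2 of the pyranone with ring opening. The fallback sets out from 8 and avoids methanolic base. Wittig reaction with the ylide from (bromomethyl)triphenylphosphonium bromide and KOtBu (THF, −78 °C, excess to cover the phenol) should give 2-[(Z)-2-bromoethenyl]-5-hydroxy-6,7-dimethoxy-4H-chromen-4-one F5. Dehydrobromination with Bu4NF in DMF then returns to the route at 9.

**Step 7.** Copper-mediated hydrodebromination at C4 may compete with substitution, because the ring is electron-rich after the first methoxylation and methoxide can act as a hydride donor. The fallback sets out from 11, isolated by running the methoxide displacement without copper, and forms the C4–O bond by oxidation of a C–B bond. Miyaura borylation (bis(pinacolato)diboron, PdCl2(dppf), KOAc, dioxane) should give methyl 5-methoxy-4-(4,4,5,5-tetramethyl-1,3,2-dioxaborolan-2-yl)furan-2-carboxylate F6. Oxidation (NaBO3·4H2O, THF–H2O) should give methyl 4-hydroxy-5-methoxyfuran-2-carboxylate F7. O-methylation (dimethyl sulfate, K2CO3, acetone) then returns to the route at 12.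

**Step 9.** The ketene-acetal furan may decompose or polymerise in the hot medium as it forms, or be lost on isolation. The fallback sets out from 10 and reverses the order, so that the decarboxylation is run on a robust dibromide and the sensitive furan is formed last in base. Saponification should give 4,5-dibromofuran-2-carboxylic acid F8, and copper–quinoline decarboxylation should give 2,3-dibromofuran F9. Double methoxylation (NaOMe, CuBr, MeOH–DMF, 100 °C; pentane extraction and distillation) then returns to the route at 14. This fallback presumes that the copper methoxylation of step 7 has been shown to work.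

## Further compounds

F1 | step 10 | (E)-3-(5-bromo-2,3-dimethoxyphenyl)-1-(6-hydroxy-2,3,4-trimethoxyphenyl)prop-2-en-1-one | COc1cc(Br)cc(/C=C/C(=O)c2c(O)cc(OC)c(OC)c2OC)c1OC
F2 | step 10 | 2-(5-bromo-2,3-dimethoxyphenyl)-5,6,7-trimethoxy-4H-chromen-4-one | COc1cc(Br)cc(-c2cc(=O)c3c(OC)c(OC)c(OC)cc3o2)c1OC
F3 | step 10 | 2-[2,3-dimethoxy-5-(4,4,5,5-tetramethyl-1,3,2-dioxaborolan-2-yl)phenyl]-5,6,7-trimethoxy-4H-chromen-4-one | COc1cc(B2OC(C)(C)C(C)(C)O2)cc(-c2cc(=O)c3c(OC)c(OC)c(OC)cc3o2)c1OC
F4 | step 10 | 2-(5-hydroxy-2,3-dimethoxyphenyl)-5,6,7-trimethoxy-4H-chromen-4-one | COc1cc(O)cc(-c2cc(=O)c3c(OC)c(OC)c(OC)cc3o2)c1OC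
F5 | step 6 | 2-[(Z)-2-bromoethenyl]-5-hydroxy-6,7-dimethoxy-4H-chromen-4-one | Br/C=C\c1cc(=O)c2c(O)c(OC)c(OC)cc2o1
F6 | step 7 | methyl 5-methoxy-4-(4,4,5,5-tetramethyl-1,3,2-dioxaborolan-2-yl)furan-2-carboxylate | COC(=O)c1cc(B2OC(C)(C)C(C)(C)O2)c(OC)o1
F7 | step 7 | methyl 4-hydroxy-5-methoxyfuran-2-carboxylate | COC(=O)c1cc(O)c(OC)o1
F8 | step 9 | 4,5-dibromofuran-2-carboxylic acid | OC(=O)c1cc(Br)c(Br)o1
F9 | step 9 | 2,3-dibromofuran | Brc1ccoc1Br
A1 | alternative 1 | 3-(5,6,7-trimethoxy-4-oxo-4H-chromen-2-yl)-4,5-dimethoxyphenyl methanesulfonate | COc1cc(OS(C)(=O)=O)cc(-c2cc(=O)c3c(OC)c(OC)c(OC)cc3o2)c1OC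
A2 | alternative 1 | 3-[3-oxo-3-(2,3,4-trimethoxyphenyl)propanoyl]-4,5-dimethoxyphenyl methanesulfonate | COc1cc(OS(C)(=O)=O)cc(C(=O)CC(=O)c2ccc(OC)c(OC)c2OC)c1OC
A3 | alternative 2 | 2-[5-(benzyloxy)-2,3-dimethoxyphenyl]-5,7-dihydroxy-6-methoxy-4H-chromen-4-one | COc1cc(OCc2ccccc2)cc(-c2cc(=O)c3c(O)c(OC)c(O)cc3o2)c1OC
A4 | alternative 2 | methyl 6-[5-(benzyloxy)-2,3-dimethoxyphenyl]-2-methyl-4-oxo-4H-pyran-3-carboxylate | COC(=O)c1c(C)oc(-c2cc(OCc3ccccc3)cc(OC)c2OC)cc1=O
A5 | alternative 2 | methyl methoxyacetate | COCC(=O)OC
A6 | alternative 3 | 2-[5-(benzyloxy)-2,3-dimethoxyphenyl]-5,6,7-trimethoxy-4H-chromen-4-one | COc1cc(OCc2ccccc2)cc(-c2cc(=O)c3c(OC)c(OC)c(OC)cc3o2)c1OC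
A7 | alternative 3 | 2-iodo-3,4,5-trimethoxyphenol | COc1cc(O)c(I)c(OC)c1OC
A8 | alternative 3 | 5-(benzyloxy)-1-ethynyl-2,3-dimethoxybenzene | C#Cc1cc(OCc2ccccc2)cc(OC)c1OC
A9 | alternative 3 | carbon monoxide | [C-]#[O+]
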